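## Retrosynthetic overview

1. The six-membered enone ring is made last: the target comes from a hydroxy-cyclohexane-1,3-dione by acid cyclodehydration, and that dione from a keto-lactone by intramolecular Claisen condensation. C5 is set by equilibration.
2. The keto-lactone comes from an α-allyl γ-butyrolactone and 3-methoxybut-3-en-2-one by Mukaiyama–Michael addition. This creates the quaternary C3a, with the new bond formed anti to the C3 methyl.
3. The α-allyl lactone comes from a trans-β-methyl-γ-aryl-γ-butyrolactone and allyl bromide.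
4. Key bond C2–C3: a sparteine-derived, configurationally defined 1-titanated crotyl carbamate (a homoenolate, i.e. β-acyl carbanion equivalent) adds to 3,4,5-trimethoxybenzaldehyde. It joins a natively electrophilic β-carbonyl carbon to an aldehyde carbon and sets C2, C3 and the absolute configuration in one step.
5. Ring order: the five-membered oxygen ring first (carried as a lactone), the six-membered ring second.

Assumption: (+)-sparteine is purchasable and mirrors exactly the documented (−)-sparteine crotyl carbamate homoaldol (which I recall leads to the 3S series), so the (+) ligand gives the 3R,4R adduct needed here.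

## Route

Step 1
Reactants: 1 (E)-but-2-en-1-ol; 2 N,N-diisopropylcarbamoyl chloride
Product: 3 (E)-but-2-en-1-yl N,N-diisopropylcarbamate
Conditions: NaH, THF, 0 °C → reflux
Reagents that add atoms: N,N-diisopropylcarbamoyl chloride (2), CC(C)N(C(C)C)C(Cl)=O
Why: Nucleophilic acyl substitution (O-carbamoylation) of the sodium alkoxide installs the carbamoyl group that later directs and stabilises α-lithiation; no stereocentre is formed and the E alkene is untouched.

Step 2
Reactants: 3 (E)-but-2-en-1-yl N,N-diisopropylcarbamate; 4 3,4,5-trimethoxybenzaldehyde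
Product: 7 (1Z,3R,4R)-4-hydroxy-3-methyl-4-(3,4,5-trimethoxyphenyl)but-1-en-1-yl N,N-diisopropylcarbamate, via lithiated carbamate 5 (not isolated), via allyltitanium reagent 6 (not isolated)
Conditions: n-BuLi, (+)-sparteine, pentane/cyclohexane, −70 °C, 3 h (crystallisation); Ti(OiPr)4, −70 °C; 4 (in toluene), −70 °C → rt; aq. HCl
Reagents that add atoms: n-butyllithium, [Li]CCCC (lithium in 5 only); Ti(OiPr)4, CC(C)O[Ti](OC(C)C)(OC(C)C)OC(C)C (titanium unit in 6 only)
Why: Hoppe asymmetric homoaldol reaction (homoenolate umpolung): sparteine-directed deprotonation with crystallisation-driven dynamic resolution gives one α-lithio carbamate 5, lithium-to-titanium exchange with inversion gives 6, and 6 adds through its γ-carbon in a closed chair (Zimmerman–Traxler) transition state with aryl equatorial and carbamoyloxy axial, which sets the two new centres anti (both R, the future trans C2-aryl/C3-methyl) and the enol carbamate Z.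

Step 3
Reactants: 7 (1Z,3R,4R)-homoaldol adduct
Product: 9 (4R,5R)-4-methyl-5-(3,4,5-trimethoxyphenyl)dihydrofuran-2(3H)-one, via lactol 8 (not isolated)
Conditions: Hg(OAc)2 (5 mol%), MeSO3H (1.1 equiv), THF/H2O, rt; then TEMPO (10 mol%), PhI(OAc)2, CH2Cl2, rt
Reagents that add atoms: water, O (the lactol oxygen that becomes the lactone carbonyl oxygen)
Why: Hg(OAc)2-assisted acid solvolysis of the enol carbamate (a masked aldehyde) lets the benzylic hydroxyl close onto C1 to the five-membered lactol with loss of the carbamate as amine and CO2, and TEMPO/PhI(OAc)2 (oxoammonium) oxidation gives the lactone; no stereocentre is touched because the benzylic C–O bond is never broken, anti becomes 4,5-trans, and recrystallisation of 9 raises the ee.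

Step 4
Reactants: 9 (4R,5R)-lactone; 10 allyl bromide
Product: 11 (3R,4R,5R)-3-allyl-4-methyl-5-(3,4,5-trimethoxyphenyl)dihydrofuran-2(3H)-one
Conditions: LiN(iPr)2 (1.1 equiv), THF, −78 °C; allyl bromide, −78 → −40 °C
Reagents that add atoms: allyl bromide (10), C=CCBr
Why: SN2 alkylation of the lithium lactone enolate occurs anti to the adjacent C4 methyl group to give the 3,4-trans product, although this centre is planarised again in step 6 so only clean mono-allylation matters.

Step 5
Reactants: 12 3,3-dimethoxybutan-2-one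
Product: 13 3-methoxybut-3-en-2-one
Conditions: p-TsOH (1 mol%), hydroquinone (trace), neat, 150 °C, MeOH distilled off; then distillation
Reagents that add atoms: none
Why: Acid-catalysed thermal elimination of methanol from the α-keto ketal (ketal to enol ether) is driven by removal of methanol and can only give the 2-methoxy enone; no stereocentre.

Step 6
Reactants: 11 (3R,4R,5R)-3-allyl lactone; 13 3-methoxybut-3-en-2-one
Product: 16 (3R,4R,5R)-3-allyl-3-(2-methoxy-3-oxobutyl)-4-methyl-5-(3,4,5-trimethoxyphenyl)dihydrofuran-2(3H)-one (epimer mixture at the side-chain methoxy carbon), via silyl ketene acetal 14 (not isolated), via silyl enol ether 15 (not isolated)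
Conditions: LiN(iPr)2, THF, −78 °C; Me3SiCl, → 0 °C; solvent switch to CH2Cl2; 13 (1.5 equiv), Me3SiOTf (10 mol%), −78 °C; aq. HCl work-up
Reagents that add atoms: chlorotrimethylsilane, C[Si](C)(C)Cl (silicon in 14 and 15 only)
Why: Mukaiyama–Michael addition: O-silylation of 13 turns the captodative enone into a 2-methoxy-siloxyallyl cation that the ketene acetal 14 attacks at its CH2 terminus on the face anti to the adjacent C4 methyl group, so the new chain ends trans and the allyl group cis to that methyl (3R quaternary centre, the future C3a), while the side-chain methoxy centre forms unselectively and is corrected in step 7.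

Step 7
Reactants: 16 keto-lactone
Product: 19 (2R,3R,3aR,5R)-3a-allyl-5-methoxy-3-methyl-2-(3,4,5-trimethoxyphenyl)-3,3a,4,5-tetrahydrobenzofuran-6(2H)-one (target), via hydroxy diketone 17 (not isolated), via C5 epimer 18 (not isolated)
Conditions: KOtBu (2.5 equiv), THF, 0 °C → rt; 2 M HCl, THF, rt; then K2CO3 (0.2 equiv), MeOH, rt
Reagents that add atoms: none
Why: Dieckmann-type intramolecular Claisen condensation of the methyl ketone enolate on the lactone carbonyl (5-oxohexanoate to cyclohexane-1,3-dione, driven by the dione enolate) forms the six-membered ring and frees the benzylic hydroxyl, acid then re-closes the five-membered ring by hemiketalisation–dehydration at C7a with the C2–O bond untouched, and base equilibration through the C5 enolate places the methoxy group pseudo-equatorial, trans to the pseudo-axial allyl group (5R).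

## Compound list

1 | (E)-but-2-en-1-ol | C/C=C/CO | starting material
2 | N,N-diisopropylcarbamoyl chloride | CC(C)N(C(C)C)C(Cl)=O | starting material
3 | (E)-but-2-en-1-yl N,N-diisopropylcarbamate | C/C=C/COC(=O)N(C(C)C)C(C)C | intermediate
4 | 3,4,5-trimethoxybenzaldehyde | COc1cc(C=O)cc(OC)c1OC | starting material
5 | (R,E)-1-lithiobut-2-en-1-yl N,N-diisopropylcarbamate (as its (+)-sparteine complex) | C/C=C/[C@@H]([Li])OC(=O)N(C(C)C)C(C)C | intermediate
6 | (S,E)-1-(triisopropoxytitanio)but-2-en-1-yl N,N-diisopropylcarbamate | C/C=C/[C@H]([Ti](OC(C)C)(OC(C)C)OC(C)C)OC(=O)N(C(C)C)C(C)C | intermediate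
7 | (1Z,3R,4R)-4-hydroxy-3-methyl-4-(3,4,5-trimethoxyphenyl)but-1-en-1-yl N,N-diisopropylcarbamate | CC(C)N(C(C)C)C(=O)O/C=C\[C@@H](C)[C@@H](O)c1cc(OC)c(OC)c(OC)c1 | intermediate
8 | (2RS,4R,5R)-4-methyl-5-(3,4,5-trimethoxyphenyl)tetrahydrofuran-2-ol | OC1C[C@@H](C)[C@H](c2cc(OC)c(OC)c(OC)c2)O1 | intermediate
9 | (4R,5R)-4-methyl-5-(3,4,5-trimethoxyphenyl)dihydrofuran-2(3H)-one | O=C1C[C@@H](C)[C@H](c2cc(OC)c(OC)c(OC)c2)O1 | intermediate
10 | allyl bromide | C=CCBr | starting material
11 | (3R,4R,5R)-3-allyl-4-methyl-5-(3,4,5-trimethoxyphenyl)dihydrofuran-2(3H)-one | O=C1[C@H](CC=C)[C@@H](C)[C@H](c2cc(OC)c(OC)c(OC)c2)O1 | intermediate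
12 | 3,3-dimethoxybutan-2-one | CC(=O)C(C)(OC)OC | starting material
13 | 3-methoxybut-3-en-2-one | CC(=O)C(=C)OC | intermediate
14 | (4R,5R)-3-allyl-4-methyl-5-(3,4,5-trimethoxyphenyl)-2-(trimethylsilyloxy)-4,5-dihydrofuran | C[Si](C)(C)OC1=C(CC=C)[C@@H](C)[C@H](c2cc(OC)c(OC)c(OC)c2)O1 | intermediate
15 | (3R,4R,5R)-3-allyl-3-[2-methoxy-3-(trimethylsilyloxy)but-2-en-1-yl]-4-methyl-5-(3,4,5-trimethoxyphenyl)dihydrofuran-2(3H)-one | O=C1[C@](CC=C)(CC(OC)=C(C)O[Si](C)(C)C)[C@@H](C)[C@H](c2cc(OC)c(OC)c(OC)c2)O1 | intermediate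
16 | (3R,4R,5R)-3-allyl-3-(2-methoxy-3-oxobutyl)-4-methyl-5-(3,4,5-trimethoxyphenyl)dihydrofuran-2(3H)-one (side-chain epimers) | O=C1[C@](CC=C)(CC(OC)C(C)=O)[C@@H](C)[C@H](c2cc(OC)c(OC)c(OC)c2)O1 | intermediate
17 | (4R)-4-allyl-4-[(1R,2R)-1-hydroxy-1-(3,4,5-trimethoxyphenyl)propan-2-yl]-6-methoxycyclohexane-1,3-dione (C6 epimers) | C=CC[C@@]1(CC(OC)C(=O)CC1=O)[C@@H](C)[C@@H](O)c1cc(OC)c(OC)c(OC)c1 | intermediate
18 | (2R,3R,3aR,5S)-3a-allyl-5-methoxy-3-methyl-2-(3,4,5-trimethoxyphenyl)-3,3a,4,5-tetrahydrobenzofuran-6(2H)-one | C=CC[C@]12C[C@H](OC)C(=O)C=C1O[C@@H](c1cc(OC)c(OC)c(OC)c1)[C@@H]2C | intermediate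
19 | (2R,3R,3aR,5R)-3a-allyl-5-methoxy-3-methyl-2-(3,4,5-trimethoxyphenyl)-3,3a,4,5-tetrahydrobenzofuran-6(2H)-one | C=CC[C@]12C[C@@H](OC)C(=O)C=C1O[C@@H](c1cc(OC)c(OC)c(OC)c1)[C@@H]2C | target

## Step count and risks

Total step count: 7. Longest linear sequence: 6 steps (1 → 3 → 7 → 9 → 11 → 16 → 19); step 5 is a one-step reagent preparation.

Most likely to fail, in this order:

**Step 6** (reactivity of the captodative acceptor 13, and face selectivity at the quaternary centre). The fallback sets out from 11 and comes back at 16; it brings in the C5 oxygen after the C–C bond instead of with it. Compound 11 is converted as before into 14 and added to but-3-en-2-one (Me3SiOTf cat., CH2Cl2, −78 °C, Et3N quench), which gives the regiodefined trimethylsilyl enol ether F1. Rubottom oxidation of F1 (mCPBA, NaHCO3, CH2Cl2, 0 °C, then citric acid/MeOH) gives the α-hydroxy ketone F2. O-methylation (Me3OBF4, 1,8-bis(dimethylamino)naphthalene, CH2Cl2) returns to 16.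

**Step 7** (retro-Michael or wrong-site enolisation under KOtBu; acid-labile benzylic alcohol in 17). The fallback sets out from 16 and comes back at 19; it replaces the condensation by an olefination that never opens the lactone. Compound 16 is brominated at the methyl group (LiN(SiMe3)2, THF, −78 °C; NBS) to the bromomethyl ketone F3. PPh3 in toluene gives the phosphonium bromide F4, and aqueous Na2CO3 gives the stabilised acylphosphorane F5. Heating F5 in toluene (110 °C) closes C7=C7a by intramolecular Wittig olefination of the lactone carbonyl, and the same K2CO3/MeOH equilibration at C5 delivers 19.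

**Step 2** (ee depends on the crystallisation of the (+)-sparteine complex). The fallback sets out from 3 and 4 and comes back at 7; it takes the absolute configuration from a resolution instead of from the deprotonation. The ligand-free variant (n-BuLi, TMEDA, Et2O, −78 °C; Ti(OiPr)4; then 4) gives the same Z-anti adduct as the racemate, that is 7 together with its enantiomer, the (1Z,3S,4S) adduct F6. Preparative chromatography on a chiral stationary phase separates F6 from 7, which continues into step 3.

## Further compounds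

F1 | step 6 | (3R,4R,5R)-3-allyl-4-methyl-3-[3-(trimethylsilyloxy)but-2-en-1-yl]-5-(3,4,5-trimethoxyphenyl)dihydrofuran-2(3H)-one | O=C1[C@](CC=C)(CC=C(C)O[Si](C)(C)C)[C@@H](C)[C@H](c2cc(OC)c(OC)c(OC)c2)O1
F2 | step 6 | (3R,4R,5R)-3-allyl-3-(2-hydroxy-3-oxobutyl)-4-methyl-5-(3,4,5-trimethoxyphenyl)dihydrofuran-2(3H)-one (side-chain epimers) | O=C1[C@](CC=C)(CC(O)C(C)=O)[C@@H](C)[C@H](c2cc(OC)c(OC)c(OC)c2)O1
F3 | step 7 | (3R,4R,5R)-3-allyl-3-(4-bromo-2-methoxy-3-oxobutyl)-4-methyl-5-(3,4,5-trimethoxyphenyl)dihydrofuran-2(3H)-one | O=C1[C@](CC=C)(CC(OC)C(=O)CBr)[C@@H](C)[C@H](c2cc(OC)c(OC)c(OC)c2)O1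
F4 | step 7 | triphenylphosphonium bromide derived from F3 | O=C1[C@](CC=C)(CC(OC)C(=O)C[P+](c2ccccc2)(c2ccccc2)c2ccccc2)[C@@H](C)[C@H](c2cc(OC)c(OC)c(OC)c2)O1.[Br-]
F5 | step 7 | acylphosphorane derived from F4 | O=C1[C@](CC=C)(CC(OC)C(=O)C=P(c2ccccc2)(c2ccccc2)c2ccccc2)[C@@H](C)[C@H](c2cc(OC)c(OC)c(OC)c2)O1
F6 | step 2 | (1Z,3S,4S)-4-hydroxy-3-methyl-4-(3,4,5-trimethoxyphenyl)but-1-en-1-yl N,N-diisopropylcarbamate | CC(C)N(C(C)C)C(=O)O/C=C\[C@H](C)[C@H](O)c1cc(OC)c(OC)c(OC)c1
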